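**Assumption:** the target SMILES has no stereocentre, and the biaryl axis (three small ortho substituents) is not configurationally stable, so there is nothing to set; the compound is made as the single achiral structure given. Apigenin trimethyl ether 6 is taken as a catalogue compound.

**Retrosynthetic overview**
1. Target 9 comes from global O-demethylation of hexamethyl ether 8.
2. 8 is cut at the biaryl bond (isoflavone C3' to flavone C8): Suzuki–Miyaura coupling of boronate 5 with iodide 7.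
3. 7 comes from C8 iodination of bought 6, so the flavone rings are purchased intact.
4. 5 comes from Miyaura borylation of bromoisoflavone 4.
5. 4 comes from 3,5-dimethoxyphenol 1 and arylacetic acid 2. Its pyranone ring (ring C of the isoflavone) is the only ring built and is formed first; the biaryl bond is made last before deprotection.

**Route**

Step 1
Reactants: 1 3,5-dimethoxyphenol; 2 2-(3-bromo-4-methoxyphenyl)acetic acid
Product: 4 bromoisoflavone 3-(3-bromo-4-methoxyphenyl)-5,7-dimethoxy-4H-chromen-4-one, via deoxybenzoin 3 (not isolated)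
Conditions: BF3·OEt2 (neat, as solvent), 85 °C, 2 h; then DMF, MsCl (3 equiv), 50 → 90 °C, 2 h; aq NaOAc work-up
Reagents that add atoms: N,N-dimethylformamide, CN(C)C=O (supplies C-2 of the chromenone)
Why: BF3-promoted Friedel–Crafts (Fries-type) acylation ortho to the chelating phenol OH gives deoxybenzoin 3, whose methylene is formylated by the MsCl/DMF Vilsmeier-type reagent and closes onto the phenol with loss of dimethylamine (one-pot deoxybenzoin isoflavone synthesis); no stereocentre is formed.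

Step 2
Reactants: 4 bromoisoflavone 3-(3-bromo-4-methoxyphenyl)-5,7-dimethoxy-4H-chromen-4-one
Product: 5 pinacol boronate 5,7-dimethoxy-3-[4-methoxy-3-(4,4,5,5-tetramethyl-1,3,2-dioxaborolan-2-yl)phenyl]-4H-chromen-4-one
Conditions: B2pin2 (1.3 equiv), PdCl2(dppf) (5 mol%), KOAc (3 equiv), 1,4-dioxane, 90 °C
Reagents that add atoms: bis(pinacolato)diboron, CC1(C)OB(OC1(C)C)B1OC(C)(C)C(C)(C)O1
Why: Miyaura borylation of the only aryl bromide; the weak acetate base leaves the base-sensitive isoflavone pyranone ring and the new boronate untouched.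

Step 3
Reactants: 6 apigenin trimethyl ether 5,7-dimethoxy-2-(4-methoxyphenyl)-4H-chromen-4-one
Product: 7 iodoflavone 8-iodo-5,7-dimethoxy-2-(4-methoxyphenyl)-4H-chromen-4-one
Conditions: NIS (1.05 equiv), TFA (cat.), MeCN/CH2Cl2, 0 °C → rt
Reagents that add atoms: N-iodosuccinimide, O=C1CCC(=O)N1I
Why: Electrophilic aromatic iodination; in the fully O-methylated ring A the doubly activated C8 is more accessible than C6 (flanked by two OMe groups), and ring B and C3 are far less nucleophilic.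

Step 4
Reactants: 5 pinacol boronate 5,7-dimethoxy-3-[4-methoxy-3-(4,4,5,5-tetramethyl-1,3,2-dioxaborolan-2-yl)phenyl]-4H-chromen-4-one; 7 iodoflavone 8-iodo-5,7-dimethoxy-2-(4-methoxyphenyl)-4H-chromen-4-one
Product: 8 hexamethyl ether 8-[5-(5,7-dimethoxy-4-oxo-4H-chromen-3-yl)-2-methoxyphenyl]-5,7-dimethoxy-2-(4-methoxyphenyl)-4H-chromen-4-one
Conditions: Pd(OAc)2 (5 mol%), SPhos (2-dicyclohexylphosphino-2',6'-dimethoxybiphenyl, 10 mol%), K3PO4 (3 equiv), 1,4-dioxane/H2O 5:1, 90 °C; 5 used in 1.3-fold excess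
Reagents that add atoms: none
Why: Suzuki–Miyaura cross-coupling; the bulky electron-rich biarylphosphine handles the tri-ortho-substituted biaryl, the phosphate base spares the isoflavone ring, and the new axis is not a stable stereoelement.

Step 5
Reactants: 8 hexamethyl ether 8-[5-(5,7-dimethoxy-4-oxo-4H-chromen-3-yl)-2-methoxyphenyl]-5,7-dimethoxy-2-(4-methoxyphenyl)-4H-chromen-4-one
Product: 9 target 8-[5-(5,7-dihydroxy-4-oxo-4H-chromen-3-yl)-2-hydroxyphenyl]-5,7-dihydroxy-2-(4-hydroxyphenyl)-4H-chromen-4-one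
Conditions: BBr3 (20 equiv), CH2Cl2, −78 °C → rt, 24 h; then MeOH, H2O
Reagents that add atoms: none
Why: Lewis-acid aryl methyl ether cleavage (six-fold) at or below room temperature, mild enough to avoid acid-induced ring-opening and Wessely–Moser isomerisation of the 8-aryl flavone to the 6-aryl isomer.

**Compound list**
1 | 3,5-dimethoxyphenol | COc1cc(O)cc(OC)c1 | starting material
2 | 2-(3-bromo-4-methoxyphenyl)acetic acid | COc1ccc(CC(=O)O)cc1Br | starting material
3 | 2-(3-bromo-4-methoxyphenyl)-1-(2-hydroxy-4,6-dimethoxyphenyl)ethan-1-one (deoxybenzoin) | COc1cc(O)c(C(=O)Cc2ccc(OC)c(Br)c2)c(OC)c1 | intermediate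
4 | 3-(3-bromo-4-methoxyphenyl)-5,7-dimethoxy-4H-chromen-4-one | COc1cc(OC)c2c(=O)c(-c3ccc(OC)c(Br)c3)coc2c1 | intermediate
5 | 5,7-dimethoxy-3-[4-methoxy-3-(4,4,5,5-tetramethyl-1,3,2-dioxaborolan-2-yl)phenyl]-4H-chromen-4-one | COc1cc(OC)c2c(=O)c(-c3ccc(OC)c(B4OC(C)(C)C(C)(C)O4)c3)coc2c1 | intermediate
6 | 5,7-dimethoxy-2-(4-methoxyphenyl)-4H-chromen-4-one (apigenin trimethyl ether) | COc1ccc(-c2cc(=O)c3c(OC)cc(OC)cc3o2)cc1 | starting material
7 | 8-iodo-5,7-dimethoxy-2-(4-methoxyphenyl)-4H-chromen-4-one | COc1ccc(-c2cc(=O)c3c(OC)cc(OC)c(I)c3o2)cc1 | intermediate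
8 | 8-[5-(5,7-dimethoxy-4-oxo-4H-chromen-3-yl)-2-methoxyphenyl]-5,7-dimethoxy-2-(4-methoxyphenyl)-4H-chromen-4-one | COc1ccc(-c2cc(=O)c3c(OC)cc(OC)c(-c4cc(-c5coc6cc(OC)cc(OC)c6c5=O)ccc4OC)c3o2)cc1 | intermediate
9 | 8-[5-(5,7-dihydroxy-4-oxo-4H-chromen-3-yl)-2-hydroxyphenyl]-5,7-dihydroxy-2-(4-hydroxyphenyl)-4H-chromen-4-one | O=c1c(-c2ccc(O)c(-c3c(O)cc(O)c4c(=O)cc(-c5ccc(O)cc5)oc34)c2)coc2cc(O)cc(O)c12 | target

**Totals:** 5 steps; longest linear sequence 4 steps (steps 1, 2, 4, 5); step 3 is a one-step side branch.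

**Steps most likely to fail, each with a fallback**

Step 4 (hindered biaryl coupling; risks are protodeboronation of 5 and slow oxidative addition/transmetalation at the crowded C8). The fallback sets out from 2 and 7 and comes back at 8. It forms the biaryl bond with a small, cheap boron partner used in excess, and builds the isoflavone ring afterwards. Acid 2 is esterified (MeOH, cat. H2SO4, reflux) to methyl 2-(3-bromo-4-methoxyphenyl)acetate F3. This is borylated (B2pin2, PdCl2(dppf), KOAc, dioxane, 90 °C) to methyl 2-[4-methoxy-3-(4,4,5,5-tetramethyl-1,3,2-dioxaborolan-2-yl)phenyl]acetate F4. With no isoflavone present, 2–3 equiv of this boronate can be coupled with 7 under more forcing conditions (Pd(OAc)2/SPhos, K3PO4, dioxane/H2O, 100 °C) to give methyl 2-{3-[5,7-dimethoxy-2-(4-methoxyphenyl)-4-oxo-4H-chromen-8-yl]-4-methoxyphenyl}acetate F5. Saponification (LiOH, THF/H2O, rt) gives 2-{3-[5,7-dimethoxy-2-(4-methoxyphenyl)-4-oxo-4H-chromen-8-yl]-4-methoxyphenyl}acetic acid F6. This acid acylates phenol 1 in BF3·OEt2 at 85 °C to the deoxybenzoin 2-{3-[5,7-dimethoxy-2-(4-methoxyphenyl)-4-oxo-4H-chromen-8-yl]-4-methoxyphenyl}-1-(2-hydroxy-4,6-dimethoxyphenyl)ethan-1-one F7, which is not isolated and is closed in the same pot with DMF/MsCl to give 8.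

Step 1 (ortho versus para acylation of 1 and the efficiency of the one-pot ring closure). The fallback sets out from 2 and comes back at 4. It uses bought phloroglucinol (benzene-1,3,5-triol, Oc1cc(O)cc(O)c1), which is symmetric and so has no regiochemical question. Heating 2 with it in BF3·OEt2 at 80 °C gives the isolable deoxybenzoin 2-(3-bromo-4-methoxyphenyl)-1-(2,4,6-trihydroxyphenyl)ethan-1-one F1. BF3·OEt2/DMF/MsCl then closes it to 3-(3-bromo-4-methoxyphenyl)-5,7-dihydroxy-4H-chromen-4-one F2. Exhaustive O-methylation (Me2SO4, K2CO3, acetone, reflux) gives 4.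

Step 5 (six ether cleavages in one operation; risks are partially demethylated mixtures and insoluble borate complexes). The fallback sets out from 8 and comes back at 9. It splits the deprotection into two mechanistically different stages. BCl3 (CH2Cl2, 0 °C) removes only the two chelated peri methyl groups next to the carbonyls, giving 5-hydroxy-8-[5-(5-hydroxy-7-methoxy-4-oxo-4H-chromen-3-yl)-2-methoxyphenyl]-7-methoxy-2-(4-methoxyphenyl)-4H-chromen-4-one F8. The remaining four ethers are then cleaved by SN2 attack of a thiolate rather than by a Lewis acid (NaSEt, DMF, 130 °C, then acidic work-up), giving 9. The phenoxides formed along the way protect both pyranone rings from nucleophilic opening.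

**Further compounds**
F1 | step 1 | 2-(3-bromo-4-methoxyphenyl)-1-(2,4,6-trihydroxyphenyl)ethan-1-one | COc1ccc(CC(=O)c2c(O)cc(O)cc2O)cc1Br
F2 | step 1 | 3-(3-bromo-4-methoxyphenyl)-5,7-dihydroxy-4H-chromen-4-one | COc1ccc(-c2coc3cc(O)cc(O)c3c2=O)cc1Br
F3 | step 4 | methyl 2-(3-bromo-4-methoxyphenyl)acetate | COC(=O)Cc1ccc(OC)c(Br)c1
F4 | step 4 | methyl 2-[4-methoxy-3-(4,4,5,5-tetramethyl-1,3,2-dioxaborolan-2-yl)phenyl]acetate | COC(=O)Cc1ccc(OC)c(B2OC(C)(C)C(C)(C)O2)c1
F5 | step 4 | methyl 2-{3-[5,7-dimethoxy-2-(4-methoxyphenyl)-4-oxo-4H-chromen-8-yl]-4-methoxyphenyl}acetate | COC(=O)Cc1ccc(OC)c(-c2c(OC)cc(OC)c3c(=O)cc(-c4ccc(OC)cc4)oc23)c1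
F6 | step 4 | 2-{3-[5,7-dimethoxy-2-(4-methoxyphenyl)-4-oxo-4H-chromen-8-yl]-4-methoxyphenyl}acetic acid | OC(=O)Cc1ccc(OC)c(-c2c(OC)cc(OC)c3c(=O)cc(-c4ccc(OC)cc4)oc23)c1
F7 | step 4 | 2-{3-[5,7-dimethoxy-2-(4-methoxyphenyl)-4-oxo-4H-chromen-8-yl]-4-methoxyphenyl}-1-(2-hydroxy-4,6-dimethoxyphenyl)ethan-1-one | COc1cc(O)c(C(=O)Cc2ccc(OC)c(-c3c(OC)cc(OC)c4c(=O)cc(-c5ccc(OC)cc5)oc34)c2)c(OC)c1
F8 | step 5 | 5-hydroxy-8-[5-(5-hydroxy-7-methoxy-4-oxo-4H-chromen-3-yl)-2-methoxyphenyl]-7-methoxy-2-(4-methoxyphenyl)-4H-chromen-4-one | COc1ccc(-c2cc(=O)c3c(O)cc(OC)c(-c4cc(-c5coc6cc(OC)cc(O)c6c5=O)ccc4OC)c3o2)cc1
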